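**Retrosynthetic overview**

1. Target 15 ⇐ 14 ⇐ 13 ⇐ 12: the C4 carboxylic acid (tert-butyl ester acidolysis) and the terminal acetate (desilylation, acetylation) are unmasked last, without strong base.
2. Butenolide 12 ⇐ hydroxy lactone 10 by loss of water across C3–C4 (tertiary mesylate, E1cB through the C4 ester enolate).
3. Lactone 10 ⇐ (R)-β-hydroxy ester 6 + methyl pyruvate 7. The strategy rests on reading C5, C4 and the C4 carboxyl as a 3-oxygenated fatty acyl unit, and C3, its methyl and the C2 carbonyl as a pyruvate unit. The dianion of 6 forms C3–C4 (aldol), then the C5 alkoxide forms O1–C2 and closes the only ring, the five-membered lactone O1–C2–C3–C4–C5.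
4. 6 ⇐ β-keto ester 5 (Noyori hydrogenation, sets C5) ⇐ aldehyde 3 + tert-butyl diazoacetate 4 (Roskamp homologation) ⇐ diol 1.

Key step: step 5

Remark on the chemistry: ring atoms are discussed as O1, C2 (lactone C=O), C3 (C–CH3), C4 (C–CO2R), C5 (CH–chain); systematic names number the ring the other way round (chain carbon = position 2). The single stereocentre of the target is (R).

Remark on the chemistry: dianion addition anti to the C5 chain on the chelate corresponds, after closure through the C5 oxygen, to the lactone with ester and chain cis. Compound 10 is therefore drawn cis; this has no bearing on the target because C3 and C4 become sp2 in step 6.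

Remark on the chemistry: once the butenolide exists, C5–H is vinylogously acidic, so no step from 6 onwards uses an amidine base, an alkoxide or basic fluoride.

**Step 1**
Reactants: 1 tetradecane-1,14-diol
Product: 2 14-(tert-butyldimethylsilyloxy)tetradecan-1-ol
Conditions: NaH (1.0 equiv), THF, 0 °C → rt; then TBSCl (1.0 equiv), rt
Reagents that add atoms: tert-butyldimethylsilyl chloride (TBSCl), CC(C)(C)[Si](C)(C)Cl
Why: Silyl ether formation on the mono-sodium alkoxide of a symmetrical diol, in which the sparingly soluble mono-alkoxide should react with TBSCl faster than the remaining neutral hydroxyl, so that the mono-ether predominates and unreacted diol can be recycled.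

**Step 2**
Reactants: 2 14-(tert-butyldimethylsilyloxy)tetradecan-1-ol
Product: 3 14-(tert-butyldimethylsilyloxy)tetradecanal
Conditions: TEMPO (10 mol%), PhI(OAc)2 (1.1 equiv), CH2Cl2, rt
Reagents that add atoms: none
Why: Oxoammonium-mediated (TEMPO/PhI(OAc)2) oxidation takes a primary alcohol to the aldehyde without over-oxidation under anhydrous conditions and leaves the silyl ether intact.

**Step 3**
Reactants: 3 14-(tert-butyldimethylsilyloxy)tetradecanal; 4 tert-butyl diazoacetate
Product: 5 tert-butyl 16-(tert-butyldimethylsilyloxy)-3-oxohexadecanoate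
Conditions: SnCl2 (10 mol%), 4 (1.2 equiv), CH2Cl2, rt
Reagents that add atoms: none
Why: Roskamp homologation, in which the SnCl2-activated aldehyde is attacked by the diazo carbon and the resulting diazonium betaine undergoes a 1,2-hydride shift with loss of N2 to give the β-keto ester directly, under conditions mild enough for the silyl ether and the tert-butyl ester.

**Step 4**
Reactants: 5 tert-butyl 16-(tert-butyldimethylsilyloxy)-3-oxohexadecanoate
Product: 6 tert-butyl (3R)-16-(tert-butyldimethylsilyloxy)-3-hydroxyhexadecanoate
Conditions: H2 (10 bar), RuCl2[(R)-BINAP] (BINAP = 2,2'-bis(diphenylphosphino)-1,1'-binaphthyl; 0.5 mol%), degassed MeOH, 50 °C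
Reagents that add atoms: none
Why: Noyori asymmetric hydrogenation, in which the β-keto ester chelates the ruthenium hydride and the (R)-BINAP ligand directs hydride delivery to the ketone face that gives the (3R) alcohol, as it does for unbranched 3-oxoalkanoates in general, while the tert-butyl ester and the silyl ether are not reduced.

**Step 5**
Reactants: 6 tert-butyl (3R)-16-(tert-butyldimethylsilyloxy)-3-hydroxyhexadecanoate; 7 methyl pyruvate
Product: 10 tert-butyl (2R,3S)-2-[13-(tert-butyldimethylsilyloxy)tridecyl]-4-hydroxy-4-methyl-5-oxooxolane-3-carboxylate (both epimers at the carbinol carbon), via dilithium alkoxide–enolate 8 (not isolated), via dilithium aldolate 9 (not isolated)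
Conditions: LiN(iPr)2 (LDA, 2.2 equiv), THF, −78 → −20 °C; recool, 7 (1.5 equiv, freshly distilled, added rapidly), −78 °C; then → 0 °C; AcOH (2.5 equiv) quench
Reagents that add atoms: none
Why: Two equivalents of LDA should give the chelated lithium alkoxide–enolate 8 (Fráter–Seebach dianion), whose enolate carbon (C4) adds at −78 °C to the ketone carbonyl of methyl pyruvate to form C3–C4 and the bis-alkoxide 9; the closest known reaction types are dianion aldol additions of β-hydroxy esters to aldehydes and ketones and additions of lithium ester enolates to pyruvate esters. On warming, the C5 alkoxide of 9 attacks the adjacent methyl ester in a 5-exo-trig acyl substitution that expels lithium methoxide and closes the γ-lactone (O1–C2 bond), while the hindered tert-butyl ester on C4 stays exocyclic because its attack by either alkoxide could only give a four-membered ring. C5 is carried in from step 4 and is not enolisable here, so it is untouched. C4 is set by approach of the pyruvate anti to the C5 chain on the chelate ring (Fráter–Seebach sense), which after closure through the C5 oxygen places the ester cis to the chain (any trans epimer formed by base equilibration is equally usable), and C3 is formed without useful control. The selectivity that matters is addition to the ketone in preference to proton abstraction from the pyruvate methyl group, which rests on the very high electrophilicity of the α-keto ester carbonyl at −78 °C and on adding the pyruvate rapidly and in excess. Both new centres (C3, C4) become sp2 in step 6, so their configuration has no consequence.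

**Step 6**
Reactants: 10 tert-butyl (2R,3S)-2-[13-(tert-butyldimethylsilyloxy)tridecyl]-4-hydroxy-4-methyl-5-oxooxolane-3-carboxylate
Product: 12 tert-butyl (2R)-2-[13-(tert-butyldimethylsilyloxy)tridecyl]-4-methyl-5-oxo-2,5-dihydrofuran-3-carboxylate, via tertiary mesylate 11 (not isolated)
Conditions: MsCl (3 equiv), Et3N (8 equiv), CH2Cl2, −10 °C → rt
Reagents that add atoms: none
Why: Sulfene-mediated mesylation of the tertiary alcohol followed by E1cB elimination through the C4 ester enolate, in which C4–H is the only acidic β-hydrogen, the mesylate is a far better leaving group than the ring oxygen on C5 (whose C–O bond is also poorly aligned with the enolate π system), all diastereomers of 10 converge on the C3=C4 alkene, and triethylamine at or below room temperature is chosen because it should be too weak to deprotonate the vinylogously acidic C5–H of the product at a significant rate, so that the C5 configuration is retained.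

**Step 7**
Reactants: 12 tert-butyl (2R)-2-[13-(tert-butyldimethylsilyloxy)tridecyl]-4-methyl-5-oxo-2,5-dihydrofuran-3-carboxylate
Product: 13 tert-butyl (2R)-2-(13-hydroxytridecyl)-4-methyl-5-oxo-2,5-dihydrofuran-3-carboxylate
Conditions: HF·pyridine, pyridine, THF, 0 °C → rt
Reagents that add atoms: none
Why: Fluoride-driven cleavage of the primary silyl ether under buffered acidic conditions, which leave the tert-butyl ester and the butenolide untouched and, unlike basic fluoride sources, cannot deprotonate C5.

**Step 8**
Reactants: 13 tert-butyl (2R)-2-(13-hydroxytridecyl)-4-methyl-5-oxo-2,5-dihydrofuran-3-carboxylate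
Product: 14 tert-butyl (2R)-2-(13-acetoxytridecyl)-4-methyl-5-oxo-2,5-dihydrofuran-3-carboxylate
Conditions: Ac2O, pyridine, CH2Cl2, 0 °C → rt
Reagents that add atoms: acetic anhydride, CC(=O)OC(C)=O
Why: Pyridine-mediated acetylation of an unhindered primary alcohol with acetic anhydride, pyridine being too weak a base to epimerise C5.

**Step 9**
Reactants: 14 tert-butyl (2R)-2-(13-acetoxytridecyl)-4-methyl-5-oxo-2,5-dihydrofuran-3-carboxylate
Product: 15 (2R)-2-(13-acetoxytridecyl)-4-methyl-5-oxo-2,5-dihydrofuran-3-carboxylic acid (target)
Conditions: CF3CO2H/CH2Cl2 (1:3), 0 °C → rt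
Reagents that add atoms: none
Why: Acidolysis of the tert-butyl ester (E1 loss of the tert-butyl cation as 2-methylpropene) frees the C4 carboxylic acid, while the primary acetate, the butenolide and the C5 stereocentre are stable to anhydrous trifluoroacetic acid.

**Compound list**

1 | tetradecane-1,14-diol | OCCCCCCCCCCCCCCO | starting material
2 | 14-(tert-butyldimethylsilyloxy)tetradecan-1-ol | CC(C)(C)[Si](C)(C)OCCCCCCCCCCCCCCO | intermediate
3 | 14-(tert-butyldimethylsilyloxy)tetradecanal | CC(C)(C)[Si](C)(C)OCCCCCCCCCCCCCC=O | intermediate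
4 | tert-butyl diazoacetate | [N-]=[N+]=CC(=O)OC(C)(C)C | starting material
5 | tert-butyl 16-(tert-butyldimethylsilyloxy)-3-oxohexadecanoate | CC(C)(C)[Si](C)(C)OCCCCCCCCCCCCCC(=O)CC(=O)OC(C)(C)C | intermediate
6 | tert-butyl (3R)-16-(tert-butyldimethylsilyloxy)-3-hydroxyhexadecanoate | CC(C)(C)[Si](C)(C)OCCCCCCCCCCCCC[C@@H](O)CC(=O)OC(C)(C)C | intermediate
7 | methyl pyruvate (methyl 2-oxopropanoate) | CC(=O)C(=O)OC | starting material
8 | dilithium (3R)-1-tert-butoxy-16-(tert-butyldimethylsilyloxy)hexadec-1-ene-1,3-diolate (chelated; enolate oxygen cis to C3) | [Li+].[Li+].CC(C)(C)[Si](C)(C)OCCCCCCCCCCCCC[C@@H]([O-])/C=C(\[O-])OC(C)(C)C | intermediate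
9 | dilithium dialkoxide of 1-tert-butyl 4-methyl (2S)-2-[(1R)-14-(tert-butyldimethylsilyloxy)-1-hydroxytetradecyl]-3-hydroxy-3-methylbutanedioate (both C3 epimers) | [Li+].[Li+].CC(C)(C)[Si](C)(C)OCCCCCCCCCCCCC[C@@H]([O-])[C@H](C(=O)OC(C)(C)C)C(C)([O-])C(=O)OC | intermediate
10 | tert-butyl (2R,3S)-2-[13-(tert-butyldimethylsilyloxy)tridecyl]-4-hydroxy-4-methyl-5-oxooxolane-3-carboxylate (ester cis to chain; both epimers at the carbinol carbon) | CC(C)(C)[Si](C)(C)OCCCCCCCCCCCCC[C@H]1OC(=O)C(C)(O)[C@H]1C(=O)OC(C)(C)C | intermediate
11 | tert-butyl (2R,3S)-2-[13-(tert-butyldimethylsilyloxy)tridecyl]-4-methyl-4-(methylsulfonyloxy)-5-oxooxolane-3-carboxylate | CC(C)(C)[Si](C)(C)OCCCCCCCCCCCCC[C@H]1OC(=O)C(C)(OS(C)(=O)=O)[C@H]1C(=O)OC(C)(C)C | intermediate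
12 | tert-butyl (2R)-2-[13-(tert-butyldimethylsilyloxy)tridecyl]-4-methyl-5-oxo-2,5-dihydrofuran-3-carboxylate | CC(C)(C)[Si](C)(C)OCCCCCCCCCCCCC[C@H]1OC(=O)C(C)=C1C(=O)OC(C)(C)C | intermediate
13 | tert-butyl (2R)-2-(13-hydroxytridecyl)-4-methyl-5-oxo-2,5-dihydrofuran-3-carboxylate | OCCCCCCCCCCCCC[C@H]1OC(=O)C(C)=C1C(=O)OC(C)(C)C | intermediate
14 | tert-butyl (2R)-2-(13-acetoxytridecyl)-4-methyl-5-oxo-2,5-dihydrofuran-3-carboxylate | CC(=O)OCCCCCCCCCCCCC[C@H]1OC(=O)C(C)=C1C(=O)OC(C)(C)C | intermediate
15 | (2R)-2-(13-acetoxytridecyl)-4-methyl-5-oxo-2,5-dihydrofuran-3-carboxylic acid | CC(=O)OCCCCCCCCCCCCC[C@H]1OC(=O)C(C)=C1C(=O)O | target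

**Step count**

Total step count: 9
Longest linear sequence: 9 steps (1 → 15)

**Steps most likely to fail**

Step 5. Proton transfer from the pyruvate methyl group to the strongly basic dianion, followed by self-condensation of the pyruvate enolate, may outpace carbon–carbon bond formation. The bis-alkoxide may also revert by retro-aldol cleavage during the warm-up needed for ring closure.

The fallback sets out from 6 and rejoins the route at 12. It replaces the basic dianion addition by a Lewis-acid-mediated Mukaiyama aldol addition, so that the pyruvate never meets a strong base. Compound 6 is deprotonated as in step 5 and the dianion is trapped with Me3SiCl (2.5 equiv, −78 °C → rt) to give the bis-silylated ketene acetal (3R)-1-tert-butoxy-16-(tert-butyldimethylsilyloxy)-1,3-bis(trimethylsilyloxy)hexadec-1-ene F1. This is added at −78 °C in CH2Cl2 to methyl pyruvate 7 precomplexed with TiCl4. Work-up with aqueous citric acid in THF should remove the trimethylsilyl groups and leave the open-chain dihydroxy diester 1-tert-butyl 4-methyl 2-[(1R)-14-(tert-butyldimethylsilyloxy)-1-hydroxytetradecyl]-3-hydroxy-3-methylbutanedioate F2 as a diastereomer mixture. Warming with catalytic pyridinium p-toluenesulfonate in toluene should close the γ-lactone with loss of methanol to give tert-butyl (2R)-2-[13-(tert-butyldimethylsilyloxy)tridecyl]-4-hydroxy-4-methyl-5-oxooxolane-3-carboxylate F3 as a mixture of ring diastereomers. F3 is dehydrated under the conditions of step 6 and so arrives at 12.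

Step 6. Sulfonylation of the hindered, electron-poor tertiary hydroxyl may be slow. Once the butenolide is present, the C5 configuration may erode through amine-mediated vinylogous deprotonation (furanolate formation).

The fallback sets out from 10 and rejoins the route at the target 15, bypassing 12–14. It moves the dehydration into an amine-free acetic anhydride medium, in the manner of the classical acetic anhydride dehydrations of citric and citramalic acids. Aqueous CF3CO2H in CH2Cl2 removes the tert-butyl ester and the silyl ether from 10 to give (2R,3S)-4-hydroxy-2-(13-hydroxytridecyl)-4-methyl-5-oxooxolane-3-carboxylic acid F4. Heating F4 in acetic anhydride (about 100 °C, with a catalytic amount of anhydrous NaOAc only if elimination stalls) should acetylate both hydroxyls and convert the carboxyl into its mixed anhydride, giving acetic (2R,3S)-4-acetoxy-2-(13-acetoxytridecyl)-4-methyl-5-oxooxolane-3-carboxylic anhydride F5. The anhydride-activated C4–H then allows loss of acetic acid across C3–C4 to give acetic (2R)-2-(13-acetoxytridecyl)-4-methyl-5-oxo-2,5-dihydrofuran-3-carboxylic anhydride F6. Aqueous work-up hydrolyses the mixed anhydride and delivers 15.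

Step 4. The primary silyl ether may be lost to HCl released from the precatalyst in warm methanol, or enantioselection may be incomplete with the long lipophilic chain.

The fallback sets out from 3 and rejoins the route at 6. It sets the carbinol centre by reagent-controlled allyl transfer instead of ketone reduction. Brown allylboration of aldehyde 3 with (−)-Ipc2B(allyl) (Et2O, −78 °C; NaOH/H2O2 work-up) should deliver allyl to the Si face and give (4R)-17-(tert-butyldimethylsilyloxy)heptadec-1-en-4-ol F7. Ozonolysis (O3, CH2Cl2, −78 °C; PPh3) gives (3R)-16-(tert-butyldimethylsilyloxy)-3-hydroxyhexadecanal F8, which is used crude. Pinnick oxidation (NaClO2, NaH2PO4, 2-methylbut-2-ene, tBuOH/H2O) gives (3R)-16-(tert-butyldimethylsilyloxy)-3-hydroxyhexadecanoic acid F9. Esterification with tert-butyl 2,2,2-trichloroacetimidate (CH2Cl2/cyclohexane, rt) then gives 6; the carboxylic acid itself activates the imidate, so the secondary hydroxyl stays free.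

**Further compounds**

F1 | step 5 | (3R)-1-tert-butoxy-16-(tert-butyldimethylsilyloxy)-1,3-bis(trimethylsilyloxy)hexadec-1-ene | CC(C)(C)[Si](C)(C)OCCCCCCCCCCCCC[C@@H](O[Si](C)(C)C)C=C(O[Si](C)(C)C)OC(C)(C)C
F2 | step 5 | 1-tert-butyl 4-methyl 2-[(1R)-14-(tert-butyldimethylsilyloxy)-1-hydroxytetradecyl]-3-hydroxy-3-methylbutanedioate (diastereomer mixture at C2 and C3) | CC(C)(C)[Si](C)(C)OCCCCCCCCCCCCC[C@@H](O)C(C(=O)OC(C)(C)C)C(C)(O)C(=O)OC
F3 | step 5 | tert-butyl (2R)-2-[13-(tert-butyldimethylsilyloxy)tridecyl]-4-hydroxy-4-methyl-5-oxooxolane-3-carboxylate (diastereomer mixture at C3 and C4) | CC(C)(C)[Si](C)(C)OCCCCCCCCCCCCC[C@H]1OC(=O)C(C)(O)C1C(=O)OC(C)(C)C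
F4 | step 6 | (2R,3S)-4-hydroxy-2-(13-hydroxytridecyl)-4-methyl-5-oxooxolane-3-carboxylic acid (both epimers at the carbinol carbon) | OCCCCCCCCCCCCC[C@H]1OC(=O)C(C)(O)[C@H]1C(=O)O
F5 | step 6 | acetic (2R,3S)-4-acetoxy-2-(13-acetoxytridecyl)-4-methyl-5-oxooxolane-3-carboxylic anhydride | CC(=O)OCCCCCCCCCCCCC[C@H]1OC(=O)C(C)(OC(C)=O)[C@H]1C(=O)OC(C)=O
F6 | step 6 | acetic (2R)-2-(13-acetoxytridecyl)-4-methyl-5-oxo-2,5-dihydrofuran-3-carboxylic anhydride | CC(=O)OCCCCCCCCCCCCC[C@H]1OC(=O)C(C)=C1C(=O)OC(C)=O
F7 | step 4 | (4R)-17-(tert-butyldimethylsilyloxy)heptadec-1-en-4-ol | CC(C)(C)[Si](C)(C)OCCCCCCCCCCCCC[C@@H](O)CC=C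
F8 | step 4 | (3R)-16-(tert-butyldimethylsilyloxy)-3-hydroxyhexadecanal | CC(C)(C)[Si](C)(C)OCCCCCCCCCCCCC[C@@H](O)CC=O
F9 | step 4 | (3R)-16-(tert-butyldimethylsilyloxy)-3-hydroxyhexadecanoic acid | CC(C)(C)[Si](C)(C)OCCCCCCCCCCCCC[C@@H](O)CC(=O)O
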